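**Plan**
Retrosynthesis cuts, in this order: O1–C2 of ring C (Mitsunobu etherification), C4–C4a (aryllithium plus Weinreb amide), C4a–C5 and C8–C8a of ring A (cyclobutenone/siloxyalkyne benzannulation), and the benzyl–cyclobutene bond (Grignard addition to dimethyl squarate).
Forward: ring D is bought, the four-membered ring comes from dimethyl squarate, ring A is built in the benzannulation, the phenylpropanoyl chain is joined at C4a, and ring C closes last.
Enabling feature: ring A carries oxygens at C5 and C8a on either side of the acyl carbon C4a; the benzannulation delivers them differentiated (free C5 hydroxyl, silylated C8a oxygen), so only the C8a oxygen can close ring C.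
Stereochemistry: C2 comes from commercial ethyl (R)-3-hydroxy-3-phenylpropanoate and is inverted to S in the Mitsunobu closure.

Key step: step 8

Remark: locants C2 to C8a follow the chromanone numbering of the target; ring A is the benzo ring, ring C the pyranone ring, ring D the arene of the benzyl group.
Assumption: monolithium acetylide accepts oxygen from lithium tert-butyl peroxide at low temperature in the way substituted lithium acetylides do.

**Route**

Step 1
Reactants: 1 2-hydroxy-5-methoxybenzaldehyde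
Product: 2 5-methoxy-2-(methoxymethoxy)benzaldehyde
Conditions: MOMCl, i-Pr2NEt, CH2Cl2, 0 °C to rt
Reagents that add atoms: chloromethyl methyl ether, COCCl
Why: O-alkylation of the phenol (MOM protection) masks the ring D hydroxyl as an acetal that should tolerate the Grignard, hydride, organolithium and fluoride steps and leave in the final acid step.

Step 2
Reactants: 2 5-methoxy-2-(methoxymethoxy)benzaldehyde
Product: 3 [5-methoxy-2-(methoxymethoxy)phenyl]methanol
Conditions: NaBH4, MeOH, 0 °C
Reagents that add atoms: none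
Why: Borohydride reduction of the aryl aldehyde to the benzylic alcohol leaves the acetal untouched.

Step 3
Reactants: 3 [5-methoxy-2-(methoxymethoxy)phenyl]methanol
Product: 4 2-(chloromethyl)-4-methoxy-1-(methoxymethoxy)benzene
Conditions: PPh3, NCS, CH2Cl2, 0 °C
Reagents that add atoms: N-chlorosuccinimide, O=C1CCC(=O)N1Cl
Why: Appel-type chlorination through an alkoxyphosphonium ion converts the electron-rich benzylic alcohol to the chloride under neutral conditions, so the acid-labile acetal is kept.

Step 4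
Reactants: 4 2-(chloromethyl)-4-methoxy-1-(methoxymethoxy)benzene; 5 dimethyl squarate
Product: 9 3-methoxy-4-[5-methoxy-2-(methoxymethoxy)benzyl]cyclobut-3-ene-1,2-dione, via benzylic Grignard reagent 6 (not isolated), via chloromagnesium alkoxide adduct 7 (not isolated), via tertiary trifluoroacetate 8 (not isolated)
Conditions: Mg, THF, 0 °C; then 5, THF, −78 °C; then (CF3CO)2O, −78 to 0 °C; aq. NaHCO3
Reagents that add atoms: water, O
Why: Grignard 1,2-addition to one squarate carbonyl, then trifluoroacetylation of the tertiary alkoxide, ionisation and hydrolytic loss of methanol on work-up, is the standard entry to 3-alkoxy-4-alkylcyclobutenediones from squaric esters.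

Step 5
Reactants: 9 3-methoxy-4-[5-methoxy-2-(methoxymethoxy)benzyl]cyclobut-3-ene-1,2-dione
Product: 10 4-hydroxy-3-methoxy-2-[5-methoxy-2-(methoxymethoxy)benzyl]cyclobut-2-en-1-one (racemic)
Conditions: LiAlH(OtBu)3, THF, −78 °C
Reagents that add atoms: none
Why: The bulky hydride should attack the ketone-like carbonyl next to the methoxy-bearing carbon and not the vinylogous ester carbonyl, the established regiochemistry for 1,2-reduction of 3-alkoxy-4-alkylcyclobutenediones; the new carbinol centre is racemic and disappears on aromatisation.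

Step 6
Reactants: 10 4-hydroxy-3-methoxy-2-[5-methoxy-2-(methoxymethoxy)benzyl]cyclobut-2-en-1-one
Product: 11 3,4-dimethoxy-2-[5-methoxy-2-(methoxymethoxy)benzyl]cyclobut-2-en-1-one (racemic)
Conditions: MeI, Ag2O, MeCN, rt, dark
Reagents that add atoms: iodomethane, CI
Why: Silver oxide promoted O-methylation (Purdie methylation) caps the acid- and base-sensitive 4-hydroxycyclobutenone under near-neutral conditions and installs the future C6 methoxy group.

Step 7
Reactants: 12 acetylene; 13 triisopropylsilyl trifluoromethanesulfonate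
Product: 16 triisopropylsiloxyacetylene, via lithium acetylide 14 (not isolated), via lithium ethynolate 15 (not isolated)
Conditions: n-BuLi, THF, −78 °C; t-BuOOLi (from t-BuOOH and LiN(SiMe3)2), −78 to −30 °C; then 13, −78 to 0 °C
Reagents that add atoms: tert-butyl hydroperoxide, CC(C)(C)OO
Why: Electrophilic oxygen transfer from lithium tert-butyl peroxide to a lithium acetylide gives the ynolate, which the hindered silyl triflate silylates on oxygen, the known route to 1-siloxyalkynes; the low temperature should keep monolithium acetylide from disproportionating.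

Step 8
Reactants: 11 3,4-dimethoxy-2-[5-methoxy-2-(methoxymethoxy)benzyl]cyclobut-2-en-1-one; 16 triisopropylsiloxyacetylene
Product: 21 2,3-dimethoxy-4-[5-methoxy-2-(methoxymethoxy)benzyl]-5-(triisopropylsiloxy)phenol, via vinylketene 17 (not isolated), via 4-vinylcyclobutenone 18 (not isolated), via dienylketene 19 (not isolated), via cyclohexa-2,4-dienone 20 (not isolated)
Conditions: 16 (2 equiv), degassed toluene, 80 °C then 110 °C, sealed tube
Reagents that add atoms: none
Why: Heating opens 11 by a conrotatory 4π electrocyclic reaction (methoxy rotating outward) to vinylketene 17, whose carbonyl carbon is attacked by the unsubstituted carbon of 16 in a [2+2] cycloaddition that forms the C4a–C5 and C8–C8a bonds of 18. A second 4π opening gives dienylketene 19, and ring A closes by thermal 6π electrocyclisation (re-forming C5–C6) to dienone 20, which tautomerises to the phenol. This is the Danheiser benzannulation of a cyclobutenone with a siloxyalkyne, which is known to give resorcinol monosilyl ethers. No stereocentre is created, and the racemic methoxy-bearing carbon of 11 becomes aromatic C6. The one selectivity needed is the orientation of the ketene–alkyne cycloaddition, secured by the polarisation of the ynol ether (nucleophilic at the carbon remote from oxygen) against the electrophilic ketene carbon, which places the siloxy group meta and the benzyl group para to the new hydroxyl. The two oxygens flanking C4a thus emerge as a free phenol (C5) and a silyl ether (C8a).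

Step 9
Reactants: 21 2,3-dimethoxy-4-[5-methoxy-2-(methoxymethoxy)benzyl]-5-(triisopropylsiloxy)phenol
Product: 22 2-bromo-5,6-dimethoxy-4-[5-methoxy-2-(methoxymethoxy)benzyl]-3-(triisopropylsiloxy)phenol
Conditions: NBS, CH2Cl2, −78 to 0 °C, dark
Reagents that add atoms: N-bromosuccinimide, O=C1CCC(=O)N1Br
Why: Electrophilic aromatic bromination should occur at C4a, the only free position of ring A, which is ortho to the free hydroxyl and to the siloxy group and para to a methoxy group and so far more nucleophilic than any position of ring D.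

Step 10
Reactants: 22 2-bromo-5,6-dimethoxy-4-[5-methoxy-2-(methoxymethoxy)benzyl]-3-(triisopropylsiloxy)phenol
Product: 23 {6-bromo-3,4-dimethoxy-5-(methoxymethoxy)-2-[5-methoxy-2-(methoxymethoxy)benzyl]phenoxy}triisopropylsilane
Conditions: NaH, MOMCl, THF, 0 °C to rt
Reagents that add atoms: chloromethyl methyl ether, COCCl
Why: O-alkylation of the sodium phenoxide (MOM protection) blocks the C5 oxygen so that later only the C8a oxygen can close ring C.

Step 11
Reactants: 24 ethyl (R)-3-hydroxy-3-phenylpropanoate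
Product: 25 ethyl (R)-3-phenyl-3-(triethylsiloxy)propanoate
Conditions: TESCl, imidazole, CH2Cl2, 0 °C to rt
Reagents that add atoms: chlorotriethylsilane, CC[Si](Cl)(CC)CC
Why: Silylation of the secondary benzylic alcohol prevents alkoxide formation and retro-aldol cleavage in the acylation step and does not touch the stereocentre.

Step 12
Reactants: 25 ethyl (R)-3-phenyl-3-(triethylsiloxy)propanoate
Product: 26 (R)-N-methoxy-N-methyl-3-phenyl-3-(triethylsiloxy)propanamide
Conditions: MeNH(OMe)·HCl, i-PrMgCl, THF, −20 to 0 °C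
Reagents that add atoms: N,O-dimethylhydroxylamine hydrochloride, CNOC.Cl
Why: Aminolysis of the ester by the chloromagnesium amide of N,O-dimethylhydroxylamine gives the Weinreb amide; the stereocentre is not alpha to the carbonyl and is not at risk.

Step 13
Reactants: 23 {6-bromo-3,4-dimethoxy-5-(methoxymethoxy)-2-[5-methoxy-2-(methoxymethoxy)benzyl]phenoxy}triisopropylsilane; 26 (R)-N-methoxy-N-methyl-3-phenyl-3-(triethylsiloxy)propanamide
Product: 28 (R)-1-{3,4-dimethoxy-2-(methoxymethoxy)-5-[5-methoxy-2-(methoxymethoxy)benzyl]-6-(triisopropylsiloxy)phenyl}-3-phenyl-3-(triethylsiloxy)propan-1-one, via aryllithium 27 (not isolated)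
Conditions: n-BuLi, THF, −78 °C; then 26, −78 to −40 °C; aq. NH4Cl
Reagents that add atoms: none
Why: Bromine–lithium exchange at −78 °C is faster than any deprotonation and fixes the carbanion at C4a (lithium chelated by the C5 MOM oxygen), and the Weinreb ketone synthesis then forms C4–C4a through a chelated tetrahedral intermediate that prevents over-addition.

Step 14
Reactants: 28 (R)-1-{3,4-dimethoxy-2-(methoxymethoxy)-5-[5-methoxy-2-(methoxymethoxy)benzyl]-6-(triisopropylsiloxy)phenyl}-3-phenyl-3-(triethylsiloxy)propan-1-one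
Product: 29 (R)-3-hydroxy-1-{2-hydroxy-4,5-dimethoxy-6-(methoxymethoxy)-3-[5-methoxy-2-(methoxymethoxy)benzyl]phenyl}-3-phenylpropan-1-one
Conditions: Bu4NF, AcOH, THF, 0 °C to rt
Reagents that add atoms: none
Why: Fluoride cleaves both the aryl triisopropylsilyl ether and the triethylsilyl ether, and the acetic acid buffer should keep the beta-hydroxy ketone from E1cB elimination or retro-aldol cleavage.

Step 15
Reactants: 29 (R)-3-hydroxy-1-{2-hydroxy-4,5-dimethoxy-6-(methoxymethoxy)-3-[5-methoxy-2-(methoxymethoxy)benzyl]phenyl}-3-phenylpropan-1-one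
Product: 30 (2S)-6,7-dimethoxy-5-(methoxymethoxy)-8-[5-methoxy-2-(methoxymethoxy)benzyl]-2-phenylchroman-4-one
Conditions: PPh3, DIAD, THF, 0 °C
Reagents that add atoms: none
Why: Intramolecular Mitsunobu etherification, in which the acidic ortho-acyl phenol at C8a displaces the activated secondary alcohol in a 6-exo-tet SN2 closure with inversion, should turn the R carbinol into the 2S centre, a closure precedented for chiral chroman-4-ones.

Step 16
Reactants: 30 (2S)-6,7-dimethoxy-5-(methoxymethoxy)-8-[5-methoxy-2-(methoxymethoxy)benzyl]-2-phenylchroman-4-one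
Product: 31 (2S)-5-hydroxy-8-(2-hydroxy-5-methoxybenzyl)-6,7-dimethoxy-2-phenylchroman-4-one
Conditions: HCl (3 M aq.), MeOH, 40 °C
Reagents that add atoms: none
Why: Acid-catalysed acetal exchange with methanol removes both MOM ethers, and the 2-arylchroman-4-one should keep its configuration under mild acid because ring opening to the chalcone is a base-promoted process.

**Compound list**

1 | 2-hydroxy-5-methoxybenzaldehyde | COc1ccc(O)c(C=O)c1 | starting material
2 | 5-methoxy-2-(methoxymethoxy)benzaldehyde | COCOc1ccc(OC)cc1C=O | intermediate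
3 | [5-methoxy-2-(methoxymethoxy)phenyl]methanol | COCOc1ccc(OC)cc1CO | intermediate
4 | 2-(chloromethyl)-4-methoxy-1-(methoxymethoxy)benzene | COCOc1ccc(OC)cc1CCl | intermediate
5 | dimethyl squarate (3,4-dimethoxycyclobut-3-ene-1,2-dione) | COC1=C(OC)C(=O)C1=O | starting material
6 | [5-methoxy-2-(methoxymethoxy)benzyl]magnesium chloride | COCOc1ccc(OC)cc1C[Mg]Cl | intermediate
7 | chloromagnesium 2,3-dimethoxy-1-[5-methoxy-2-(methoxymethoxy)benzyl]-4-oxocyclobut-2-en-1-olate (racemic) | COCOc1ccc(OC)cc1CC1(O[Mg]Cl)C(OC)=C(OC)C1=O | intermediate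
8 | 2,3-dimethoxy-1-[5-methoxy-2-(methoxymethoxy)benzyl]-4-oxocyclobut-2-en-1-yl trifluoroacetate (racemic) | COCOc1ccc(OC)cc1CC1(OC(=O)C(F)(F)F)C(OC)=C(OC)C1=O | intermediate
9 | 3-methoxy-4-[5-methoxy-2-(methoxymethoxy)benzyl]cyclobut-3-ene-1,2-dione | COCOc1ccc(OC)cc1CC1=C(OC)C(=O)C1=O | intermediate
10 | 4-hydroxy-3-methoxy-2-[5-methoxy-2-(methoxymethoxy)benzyl]cyclobut-2-en-1-one (racemic) | COCOc1ccc(OC)cc1CC1=C(OC)C(O)C1=O | intermediate
11 | 3,4-dimethoxy-2-[5-methoxy-2-(methoxymethoxy)benzyl]cyclobut-2-en-1-one (racemic) | COCOc1ccc(OC)cc1CC1=C(OC)C(OC)C1=O | intermediate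
12 | acetylene | C#C | starting material
13 | triisopropylsilyl trifluoromethanesulfonate | CC(C)[Si](OS(=O)(=O)C(F)(F)F)(C(C)C)C(C)C | starting material
14 | lithium acetylide | [Li]C#C | intermediate
15 | lithium ethynolate | [Li+].[O-]C#C | intermediate
16 | triisopropylsiloxyacetylene [(ethynyloxy)triisopropylsilane] | C#CO[Si](C(C)C)(C(C)C)C(C)C | intermediate
17 | (Z)-3,4-dimethoxy-2-[5-methoxy-2-(methoxymethoxy)benzyl]buta-1,3-dien-1-one | CO/C=C(\OC)C(Cc1cc(OC)ccc1OCOC)=C=O | intermediate
18 | 4-[(Z)-1,2-dimethoxyvinyl]-4-[5-methoxy-2-(methoxymethoxy)benzyl]-3-(triisopropylsiloxy)cyclobut-2-en-1-one (racemic) | O=C1C=C(O[Si](C(C)C)(C(C)C)C(C)C)C1(Cc1cc(OC)ccc1OCOC)/C(OC)=C/OC | intermediate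
19 | (3E,5Z)-5,6-dimethoxy-4-[5-methoxy-2-(methoxymethoxy)benzyl]-3-(triisopropylsiloxy)hexa-1,3,5-trien-1-one | O=C=C/C(O[Si](C(C)C)(C(C)C)C(C)C)=C(\C(OC)=C\OC)Cc1cc(OC)ccc1OCOC | intermediate
20 | 5,6-dimethoxy-4-[5-methoxy-2-(methoxymethoxy)benzyl]-3-(triisopropylsiloxy)cyclohexa-2,4-dien-1-one (racemic) | O=C1C=C(O[Si](C(C)C)(C(C)C)C(C)C)C(Cc2cc(OC)ccc2OCOC)=C(OC)C1OC | intermediate
21 | 2,3-dimethoxy-4-[5-methoxy-2-(methoxymethoxy)benzyl]-5-(triisopropylsiloxy)phenol | COc1ccc(OCOC)c(Cc2c(OC)c(OC)c(O)cc2O[Si](C(C)C)(C(C)C)C(C)C)c1 | intermediate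
22 | 2-bromo-5,6-dimethoxy-4-[5-methoxy-2-(methoxymethoxy)benzyl]-3-(triisopropylsiloxy)phenol | COc1ccc(OCOC)c(Cc2c(OC)c(OC)c(O)c(Br)c2O[Si](C(C)C)(C(C)C)C(C)C)c1 | intermediate
23 | {6-bromo-3,4-dimethoxy-5-(methoxymethoxy)-2-[5-methoxy-2-(methoxymethoxy)benzyl]phenoxy}triisopropylsilane | COc1ccc(OCOC)c(Cc2c(OC)c(OC)c(OCOC)c(Br)c2O[Si](C(C)C)(C(C)C)C(C)C)c1 | intermediate
24 | ethyl (R)-3-hydroxy-3-phenylpropanoate | CCOC(=O)C[C@@H](O)c1ccccc1 | starting material
25 | ethyl (R)-3-phenyl-3-(triethylsiloxy)propanoate | CCOC(=O)C[C@@H](O[Si](CC)(CC)CC)c1ccccc1 | intermediate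
26 | (R)-N-methoxy-N-methyl-3-phenyl-3-(triethylsiloxy)propanamide | CON(C)C(=O)C[C@@H](O[Si](CC)(CC)CC)c1ccccc1 | intermediate
27 | {3,4-dimethoxy-2-(methoxymethoxy)-5-[5-methoxy-2-(methoxymethoxy)benzyl]-6-(triisopropylsiloxy)phenyl}lithium | COc1ccc(OCOC)c(Cc2c(OC)c(OC)c(OCOC)c([Li])c2O[Si](C(C)C)(C(C)C)C(C)C)c1 | intermediate
28 | (R)-1-{3,4-dimethoxy-2-(methoxymethoxy)-5-[5-methoxy-2-(methoxymethoxy)benzyl]-6-(triisopropylsiloxy)phenyl}-3-phenyl-3-(triethylsiloxy)propan-1-one | COc1ccc(OCOC)c(Cc2c(OC)c(OC)c(OCOC)c(C(=O)C[C@@H](O[Si](CC)(CC)CC)c3ccccc3)c2O[Si](C(C)C)(C(C)C)C(C)C)c1 | intermediate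
29 | (R)-3-hydroxy-1-{2-hydroxy-4,5-dimethoxy-6-(methoxymethoxy)-3-[5-methoxy-2-(methoxymethoxy)benzyl]phenyl}-3-phenylpropan-1-one | COc1ccc(OCOC)c(Cc2c(OC)c(OC)c(OCOC)c(C(=O)C[C@@H](O)c3ccccc3)c2O)c1 | intermediate
30 | (2S)-6,7-dimethoxy-5-(methoxymethoxy)-8-[5-methoxy-2-(methoxymethoxy)benzyl]-2-phenylchroman-4-one | COc1ccc(OCOC)c(Cc2c(OC)c(OC)c(OCOC)c3c2O[C@H](c2ccccc2)CC3=O)c1 | intermediate
31 | (2S)-5-hydroxy-8-(2-hydroxy-5-methoxybenzyl)-6,7-dimethoxy-2-phenylchroman-4-one | COc1ccc(O)c(Cc2c(OC)c(OC)c(O)c3c2O[C@H](c2ccccc2)CC3=O)c1 | target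

**Step count**
Total: 16 steps. Longest linear sequence: 13 steps (steps 1 to 6, 8 to 10 and 13 to 16). Steps 7, 11 and 12 are side branches.

**Steps most likely to fail**

Step 7. Monolithium acetylide may disproportionate to insoluble dilithium acetylide before oxygen transfer is complete, and the terminal siloxyalkyne may hydrolyse or isomerise to a ketene during isolation. The fallback sets out from triflate 13 and cyclobutenone 11 and returns at bromophenol 22. Commercial trimethylsilylacetylene is lithiated with n-BuLi to lithium (trimethylsilyl)acetylide F1, oxidised with t-BuOOLi to lithium (trimethylsilyl)ethynolate F2, and O-silylated with 13 to triisopropyl{[(trimethylsilyl)ethynyl]oxy}silane F3, a substituted siloxyalkyne of the well-behaved class. Heating F3 with 11 as in step 8 should run through vinylketene 17, the silylated 4-vinylcyclobutenone F4, the silylated dienylketene F5 and the silylated cyclohexadienone F6 to the C4a-silylated phenol 2,3-dimethoxy-4-[5-methoxy-2-(methoxymethoxy)benzyl]-5-(triisopropylsiloxy)-6-(trimethylsilyl)phenol F7. NBS then effects ipso-bromodesilylation of this electron-rich arylsilane and gives 22 directly, with the bromination site fixed by silicon.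

Step 13. Acyl transfer to the carbanion may be slow next to the triisopropylsiloxy group, so that proton transfer from the alpha-methylene of the amide, or migration of silicon from oxygen to carbon on warming, takes over. The fallback sets out from ester 25 and bromide 23 and returns at ketone 28. Ester 25 is reduced with i-Bu2AlH at −78 °C to (R)-3-phenyl-3-(triethylsiloxy)propanal F8. Aryllithium 27, made from 23 as before, adds at −78 °C to this smaller and more electrophilic carbonyl to give (3R)-1-{3,4-dimethoxy-2-(methoxymethoxy)-5-[5-methoxy-2-(methoxymethoxy)benzyl]-6-(triisopropylsiloxy)phenyl}-3-phenyl-3-(triethylsiloxy)propan-1-ol F9 as a mixture of epimers at the new carbinol. Dess–Martin periodinane oxidation converges both epimers to 28.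

Step 15. The activated hydroxyl may be lost by E1cB elimination to the chalcone, whose unselective oxa-Michael closure would erode the enantiomeric purity. The fallback abandons the chiral pool, sets out from bromide 23 and returns at 30. Aryllithium 27 is acylated with N-methoxy-N-methylacetamide to 1-{3,4-dimethoxy-2-(methoxymethoxy)-5-[5-methoxy-2-(methoxymethoxy)benzyl]-6-(triisopropylsiloxy)phenyl}ethan-1-one F10. Condensation with N,N-dimethylformamide dimethyl acetal at 100 °C gives the (E)-enaminone F11. Bu4NF removes the silyl group to give the hydroxy enaminone F12, which on warming in acetic acid closes with loss of dimethylamine to 6,7-dimethoxy-5-(methoxymethoxy)-8-[5-methoxy-2-(methoxymethoxy)benzyl]-4H-chromen-4-one F13. A Hayashi–Miyaura asymmetric 1,4-addition of phenylboronic acid, catalysed by [Rh(OH)(cod)]2 and an atropisomeric bisphosphine, then sets C2 and gives 30. By analogy with cyclic enones the (S)-configured ligand is expected to give the 2S product; the antipode would be used if the facial sense proves opposite.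

**Further compounds**

F1 | step 7 | lithium (trimethylsilyl)acetylide | [Li]C#C[Si](C)(C)C
F2 | step 7 | lithium (trimethylsilyl)ethynolate | [Li+].[O-]C#C[Si](C)(C)C
F3 | step 7 | triisopropyl{[(trimethylsilyl)ethynyl]oxy}silane | C[Si](C)(C)C#CO[Si](C(C)C)(C(C)C)C(C)C
F4 | step 7 | 4-[(Z)-1,2-dimethoxyvinyl]-4-[5-methoxy-2-(methoxymethoxy)benzyl]-3-(triisopropylsiloxy)-2-(trimethylsilyl)cyclobut-2-en-1-one (racemic) | O=C1C([Si](C)(C)C)=C(O[Si](C(C)C)(C(C)C)C(C)C)C1(Cc1cc(OC)ccc1OCOC)/C(OC)=C/OC
F5 | step 7 | (3E,5Z)-5,6-dimethoxy-4-[5-methoxy-2-(methoxymethoxy)benzyl]-3-(triisopropylsiloxy)-2-(trimethylsilyl)hexa-1,3,5-trien-1-one | O=C=C([Si](C)(C)C)/C(O[Si](C(C)C)(C(C)C)C(C)C)=C(\C(OC)=C\OC)Cc1cc(OC)ccc1OCOC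
F6 | step 7 | 5,6-dimethoxy-4-[5-methoxy-2-(methoxymethoxy)benzyl]-3-(triisopropylsiloxy)-2-(trimethylsilyl)cyclohexa-2,4-dien-1-one (racemic) | O=C1C([Si](C)(C)C)=C(O[Si](C(C)C)(C(C)C)C(C)C)C(Cc2cc(OC)ccc2OCOC)=C(OC)C1OC
F7 | step 7 | 2,3-dimethoxy-4-[5-methoxy-2-(methoxymethoxy)benzyl]-5-(triisopropylsiloxy)-6-(trimethylsilyl)phenol | COc1ccc(OCOC)c(Cc2c(OC)c(OC)c(O)c([Si](C)(C)C)c2O[Si](C(C)C)(C(C)C)C(C)C)c1
F8 | step 13 | (R)-3-phenyl-3-(triethylsiloxy)propanal | O=CC[C@@H](O[Si](CC)(CC)CC)c1ccccc1
F9 | step 13 | (3R)-1-{3,4-dimethoxy-2-(methoxymethoxy)-5-[5-methoxy-2-(methoxymethoxy)benzyl]-6-(triisopropylsiloxy)phenyl}-3-phenyl-3-(triethylsiloxy)propan-1-ol (both C1 epimers) | COc1ccc(OCOC)c(Cc2c(OC)c(OC)c(OCOC)c(C(O)C[C@@H](O[Si](CC)(CC)CC)c3ccccc3)c2O[Si](C(C)C)(C(C)C)C(C)C)c1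
F10 | step 15 | 1-{3,4-dimethoxy-2-(methoxymethoxy)-5-[5-methoxy-2-(methoxymethoxy)benzyl]-6-(triisopropylsiloxy)phenyl}ethan-1-one | COc1ccc(OCOC)c(Cc2c(OC)c(OC)c(OCOC)c(C(C)=O)c2O[Si](C(C)C)(C(C)C)C(C)C)c1
F11 | step 15 | (E)-3-(dimethylamino)-1-{3,4-dimethoxy-2-(methoxymethoxy)-5-[5-methoxy-2-(methoxymethoxy)benzyl]-6-(triisopropylsiloxy)phenyl}prop-2-en-1-one | COc1ccc(OCOC)c(Cc2c(OC)c(OC)c(OCOC)c(C(=O)/C=C/N(C)C)c2O[Si](C(C)C)(C(C)C)C(C)C)c1
F12 | step 15 | (E)-3-(dimethylamino)-1-{2-hydroxy-4,5-dimethoxy-6-(methoxymethoxy)-3-[5-methoxy-2-(methoxymethoxy)benzyl]phenyl}prop-2-en-1-one | COc1ccc(OCOC)c(Cc2c(OC)c(OC)c(OCOC)c(C(=O)/C=C/N(C)C)c2O)c1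
F13 | step 15 | 6,7-dimethoxy-5-(methoxymethoxy)-8-[5-methoxy-2-(methoxymethoxy)benzyl]-4H-chromen-4-one | COc1ccc(OCOC)c(Cc2c(OC)c(OC)c(OCOC)c3c(=O)ccoc23)c1
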